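The synthesis rests on cutting the 1,4-dioxane ring at C2–C3 and O4–C4a. This exploits that C3 and O4 are the carbonyl carbon and oxygen of O-benzylvanillin, that C2 is the α-carbon of a latent carboxyl group (the CH2OH carbon), and that C4a of the benzo ring can carry iodine. In one flask a chiral boron enolate adds to the aldehyde (C2–C3, both stereocentres). The boron aldolate, unlocked by fluoride, then passes O4 to palladium inserted into C4a–I, which closes the ring. The precursor is an acyclic (4-cyano-2-iodophenoxy)acetyl oxazolidinone. Its nitrile later becomes the aldehyde from which rings C and A of the flavonol are built.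

Key step: step 2

Numbering used for the benzodioxane: O1, C2 (bears CH2OH), C3 (bears the guaiacyl ring), O4, C4a, C5 to C8, C8a. The flavonol sits on C6.
Assumption: imide 2 is taken as a purchasable compound. It is otherwise one N-acylation away from (R)-4-benzyloxazolidin-2-one and chloroacetyl chloride.

Step 1
Reactants: 1 4-hydroxy-3-iodobenzonitrile; 2 (R)-4-benzyl-3-(chloroacetyl)oxazolidin-2-one
Product: 3 (R)-4-benzyl-3-[(4-cyano-2-iodophenoxy)acetyl]oxazolidin-2-one
Conditions: K2CO3, NaI (cat.), acetone, rt to 40 °C
Reagents that add atoms: none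
Why: Williamson ether synthesis with Finkelstein activation, in which the acidic and weakly basic cyano-iodophenoxide should displace the α-halide faster than it attacks the imide carbonyl, and the auxiliary stereocentre is not touched.

Step 2
Reactants: 3 (R)-4-benzyl-3-[(4-cyano-2-iodophenoxy)acetyl]oxazolidin-2-one; 4 4-(benzyloxy)-3-methoxybenzaldehyde
Product: 7 (R)-4-benzyl-3-{[(2R,3S)-3-[4-(benzyloxy)-3-methoxyphenyl]-6-cyano-2,3-dihydro-1,4-benzodioxin-2-yl]carbonyl}oxazolidin-2-one (trans), via boron enolate 5 (not isolated), via boron aldolate 6 (not isolated)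
Conditions: Bu2BOTf (1.15 equiv), iPr2NEt (1.3 equiv), toluene, −78 to 0 °C; 4, −78 to 0 °C; then in the same flask CsF (3 equiv), Pd2(dba)3 (2.5 mol %), tBuXPhos (6 mol %), 50 °C
Reagents that add atoms: none
Why: Proposed new method: soft enolisation gives the (Z)-boron enolate 5, which adds to 4 through a Zimmerman–Traxler chair on the enolate face opposite the benzyl group of the (R)-auxiliary (Evans syn aldol), so C2–C3 forms and the auxiliary sets both new stereocentres as (2R,3S). Fluoride then converts the boron aldolate 6 into a fluoroborate that hands O4 to the arylpalladium halide formed when zerovalent palladium inserts into C4a–I, the strong B–F bond driving the exchange, and C–O reductive elimination follows. The closest known reaction types are the Evans aldol of aryloxyacetyl imides, the palladium-catalysed intramolecular etherification of 2-haloaryl ethers of secondary alcohols to 1,4-benzodioxanes, and the palladium-catalysed alkoxylation of aryl halides with alkoxyborate salts; what is new is a boron aldolate acting directly as the alkoxide donor. The six-membered dioxane ring closes by reductive elimination from a seven-membered oxapalladacycle (Pd, C4a, C8a, O1, C2, C3, O4) without breaking any bond at C2 or C3, so the syn aldolate maps onto the trans ring. The step needs oxygen transfer to outrun butyl transfer, retro-aldol and β-hydride elimination, which should be favoured by the bulky biaryl phosphine, by the absence of free alkoxide or added Brønsted base, and by adding the catalyst only after the enolate is consumed, so that enolate O- or C-arylation cannot compete. In the substrate the iodine ortho to O1 allows only the six-membered closure, 4 is non-enolisable, and any stereochemical leak gives a diastereomer of 7 that chromatography can remove because the auxiliary is still attached.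

Step 3
Reactants: 7 trans-benzodioxane imide
Product: 8 (2S,3S)-3-[4-(benzyloxy)-3-methoxyphenyl]-2-(hydroxymethyl)-2,3-dihydro-1,4-benzodioxine-6-carbonitrile
Conditions: LiBH4, THF, 0 °C
Reagents that add atoms: none
Why: Reductive cleavage of the N-acyloxazolidinone, in which hydride attacks the exocyclic imide carbonyl and should give the primary alcohol while the aryl nitrile stays inert, the spatial arrangement at C2 and C3 is kept (the C2 descriptor changes only through priorities), and the trans ring is the stable isomer in any case.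

Step 4
Reactants: 8 hydroxymethyl nitrile
Product: 9 (2S,3S)-3-[4-(benzyloxy)-3-methoxyphenyl]-2-(hydroxymethyl)-2,3-dihydro-1,4-benzodioxine-6-carbaldehyde
Conditions: DIBAL-H (3 equiv), CH2Cl2, −78 to −40 °C; then 1 M HCl
Reagents that add atoms: water, SMILES O
Why: DIBAL-H reduction of an aryl nitrile stops at the N-aluminoimine, which acid hydrolysis converts to the aldehyde, with one equivalent of hydride consumed by the free hydroxyl group.

Step 5
Reactants: 9 benzodioxane aldehyde; 10 1-[2,4-bis(benzyloxy)-6-hydroxyphenyl]ethanone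
Product: 11 (E)-1-[2,4-bis(benzyloxy)-6-hydroxyphenyl]-3-{(2S,3S)-3-[4-(benzyloxy)-3-methoxyphenyl]-2-(hydroxymethyl)-2,3-dihydro-1,4-benzodioxin-6-yl}prop-2-en-1-one
Conditions: KOH, EtOH–THF, rt
Reagents that add atoms: none
Why: Claisen–Schmidt condensation of the methyl ketone enolate with the non-enolisable aldehyde should give the (E)-chalcone, and the benzodioxane no longer carries an acidic C–H, so its stereocentres are safe in base.

Step 6
Reactants: 11 chalcone
Product: 12 5,7-bis(benzyloxy)-2-{(2S,3S)-3-[4-(benzyloxy)-3-methoxyphenyl]-2-(hydroxymethyl)-2,3-dihydro-1,4-benzodioxin-6-yl}-3-hydroxy-4H-chromen-4-one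
Conditions: H2O2 (30 %), NaOH, MeOH–THF, 0 °C to rt
Reagents that add atoms: hydrogen peroxide, SMILES OO
Why: Algar–Flynn–Oyamada reaction, in which hydroperoxide oxidises the enone, the 2'-phenoxide closes ring C at the β-carbon, and the dihydroflavonol is oxidised further to the flavonol, far from the two stereocentres.

Step 7
Reactants: 12 tribenzyl flavonol
Product: 13 2,3-dehydrosilybin B
Conditions: H2 (1 atm), Pd/C, THF–MeOH, rt
Reagents that add atoms: none
Why: Catalytic hydrogenolysis should remove the three unhindered O-benzyl groups faster than it cleaves the secondary, ring-constrained C3–O4 benzylic ether, and the flavonol double bond is not reduced under these conditions.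

Compound list
1 | 4-hydroxy-3-iodobenzonitrile | N#Cc1ccc(O)c(I)c1 | starting material
2 | (R)-4-benzyl-3-(chloroacetyl)oxazolidin-2-one | O=C(CCl)N1[C@H](Cc2ccccc2)COC1=O | starting material
3 | (R)-4-benzyl-3-[(4-cyano-2-iodophenoxy)acetyl]oxazolidin-2-one | N#Cc1ccc(OCC(=O)N2[C@H](Cc3ccccc3)COC2=O)c(I)c1 | intermediate
4 | 4-(benzyloxy)-3-methoxybenzaldehyde | COc1cc(C=O)ccc1OCc1ccccc1 | starting material
5 | (Z)-dibutylboron enolate of 3 | CCCCB(CCCC)O/C(=C\Oc1ccc(C#N)cc1I)N1[C@H](Cc2ccccc2)COC1=O | intermediate
6 | dibutylboron (2R,3S)-syn aldolate of 3 and 4 | COc1cc([C@H](OB(CCCC)CCCC)[C@@H](Oc2ccc(C#N)cc2I)C(=O)N2[C@H](Cc3ccccc3)COC2=O)ccc1OCc1ccccc1 | intermediate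
7 | (R)-4-benzyl-3-{[(2R,3S)-3-[4-(benzyloxy)-3-methoxyphenyl]-6-cyano-2,3-dihydro-1,4-benzodioxin-2-yl]carbonyl}oxazolidin-2-one | COc1cc([C@@H]2Oc3cc(C#N)ccc3O[C@H]2C(=O)N2[C@H](Cc3ccccc3)COC2=O)ccc1OCc1ccccc1 | intermediate
8 | (2S,3S)-3-[4-(benzyloxy)-3-methoxyphenyl]-2-(hydroxymethyl)-2,3-dihydro-1,4-benzodioxine-6-carbonitrile | COc1cc([C@@H]2Oc3cc(C#N)ccc3O[C@H]2CO)ccc1OCc1ccccc1 | intermediate
9 | (2S,3S)-3-[4-(benzyloxy)-3-methoxyphenyl]-2-(hydroxymethyl)-2,3-dihydro-1,4-benzodioxine-6-carbaldehyde | COc1cc([C@@H]2Oc3cc(C=O)ccc3O[C@H]2CO)ccc1OCc1ccccc1 | intermediate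
10 | 1-[2,4-bis(benzyloxy)-6-hydroxyphenyl]ethanone | CC(=O)c1c(O)cc(OCc2ccccc2)cc1OCc1ccccc1 | starting material
11 | (E)-chalcone from 9 and 10 | COc1cc([C@@H]2Oc3cc(/C=C/C(=O)c4c(O)cc(OCc5ccccc5)cc4OCc4ccccc4)ccc3O[C@H]2CO)ccc1OCc1ccccc1 | intermediate
12 | 5,7,4''-tri-O-benzyl-2,3-dehydrosilybin B (free 3-OH and CH2OH) | COc1cc([C@@H]2Oc3cc(-c4oc5cc(OCc6ccccc6)cc(OCc6ccccc6)c5c(=O)c4O)ccc3O[C@H]2CO)ccc1OCc1ccccc1 | intermediate
13 | 2,3-dehydrosilybin B, (2S,3S) in the benzodioxane | COc1cc([C@@H]2Oc3cc(-c4oc5cc(O)cc(O)c5c(=O)c4O)ccc3O[C@H]2CO)ccc1O | target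

Total step count: 7. Longest linear sequence: 7 steps (1 → 3 → 7 → 8 → 9 → 11 → 12 → 13).

Steps most likely to fail

Step 2. After fluoride addition the aldolate may revert by retro-aldol. Boron may pass a butyl group instead of oxygen to palladium. The palladium alkoxide may also undergo β-hydride elimination, which oxidises the carbinol and removes the iodine.

The fallback makes the two bonds in separate, known operations. It sets out from 3 and 4 and comes back at 8. The same Evans aldol is worked up oxidatively (H2O2, pH 7 buffer) to the isolated syn aldol F1. LiBH4 removes the auxiliary to give the (1S,2S)-diol F2. TBSCl and imidazole silylate only the primary hydroxyl to give the mono-silyl ether F3. A palladium-catalysed intramolecular etherification (Pd(OAc)2, 2-(di-tert-butylphosphino)-1,1'-binaphthyl, Cs2CO3, toluene, 65 °C) then closes the ring to the silylated benzodioxane F4. This substrate has neither an acidic C–H nor a retro-aldol path. TBAF finally gives 8.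

Step 6. The hydroperoxide adduct may close a five-membered ring instead of ring C. This is the aurone pathway, and the benzyloxy group ortho to the ketone is known to favour it.

The fallback splits ring closure and hydroxylation. It sets out from 11 and comes back at 12. Catalytic I2 in DMSO at 110 °C cyclises and dehydrogenates the chalcone to the flavone F5. Dimethyldioxirane then epoxidises the C2–C3 double bond of ring C, and catalytic TsOH opens the epoxide to the 3-hydroxyflavone 12.

Step 7. Hydrogenolysis may not stop at the three benzyl ethers and may also open the dioxane ring at the benzylic C3–O4 bond.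

The fallback replaces reductive cleavage by Lewis-acid cleavage with a cation scavenger (BCl3, pentamethylbenzene, CH2Cl2, −78 °C). It sets out from 12, comes back at 13, and passes through no new compound. A transient ionisation at C3 would re-close to the more stable trans ring, because C2 stays fixed.

Further compounds
F1 | step 2 | (R)-4-benzyl-3-[(2R,3S)-3-[4-(benzyloxy)-3-methoxyphenyl]-2-(4-cyano-2-iodophenoxy)-3-hydroxypropanoyl]oxazolidin-2-one | COc1cc([C@H](O)[C@@H](Oc2ccc(C#N)cc2I)C(=O)N2[C@H](Cc3ccccc3)COC2=O)ccc1OCc1ccccc1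
F2 | step 2 | 4-{[(1S,2S)-1-[4-(benzyloxy)-3-methoxyphenyl]-1,3-dihydroxypropan-2-yl]oxy}-3-iodobenzonitrile | COc1cc([C@H](O)[C@@H](Oc2ccc(C#N)cc2I)CO)ccc1OCc1ccccc1
F3 | step 2 | 4-{[(1S,2S)-1-[4-(benzyloxy)-3-methoxyphenyl]-3-(tert-butyldimethylsilyloxy)-1-hydroxypropan-2-yl]oxy}-3-iodobenzonitrile | COc1cc([C@H](O)[C@@H](Oc2ccc(C#N)cc2I)CO[Si](C)(C)C(C)(C)C)ccc1OCc1ccccc1
F4 | step 2 | (2S,3S)-3-[4-(benzyloxy)-3-methoxyphenyl]-2-[(tert-butyldimethylsilyloxy)methyl]-2,3-dihydro-1,4-benzodioxine-6-carbonitrile | COc1cc([C@@H]2Oc3cc(C#N)ccc3O[C@H]2CO[Si](C)(C)C(C)(C)C)ccc1OCc1ccccc1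
F5 | step 6 | 5,7-bis(benzyloxy)-2-{(2S,3S)-3-[4-(benzyloxy)-3-methoxyphenyl]-2-(hydroxymethyl)-2,3-dihydro-1,4-benzodioxin-6-yl}-4H-chromen-4-one | COc1cc([C@@H]2Oc3cc(-c4cc(=O)c5c(OCc6ccccc6)cc(OCc6ccccc6)cc5o4)ccc3O[C@H]2CO)ccc1OCc1ccccc1
F0 | step 7 | none | none
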